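**Retrosynthetic overview**

- The strategy rests on ring A of the 2,3-dihydrobenzofuran: O1 on C7a, a methoxy group on C7 and the propenyl carbon on C5 para to O1. This is the pattern left when a 3-substituted coumalate adds across an O1–C7a=C3a ketene acetal.
- Key disconnection: C7a–C7 and C3a–C4 are cut, giving the silyl ketene acetal of the (4S,5S)-trans-γ-lactone (ring B complete, C2 and C3 set) and methyl 3-bromocoumalate.
- Ring B is made first as the lactone: anti-crotylboration of the benzylated aldehyde, hydroboration and oxidative lactonisation. Ring A is then closed onto it by cycloaddition, loss of CO2 and loss of silanol.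
- Late stage: C7–Br to C7–OMe, debenzylation, then ester to aldehyde to (E)-propenyl.

Key step: step 7

Remark: the (S)-phosphoric acid is specified on the expectation that acids of this family with (R) configuration direct Re-face addition to aryl aldehydes (the enantiomeric acid would be used if the sense were opposite); sulfone 22 is taken as a purchasable reagent.

**Route**

Step 1
Reactants: 1 3-hydroxy-4,5-dimethoxybenzaldehyde
Product: 2 3-(benzyloxy)-4,5-dimethoxybenzaldehyde
Conditions: BnBr (1.2 equiv), K2CO3, DMF, rt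
Reagents that add atoms: benzyl bromide, BrCc1ccccc1
Why: Williamson etherification of the only acidic hydroxyl masks the phenol against the borane, amide base and hydride reagents used later.

Step 2
Reactants: 2 3-(benzyloxy)-4,5-dimethoxybenzaldehyde; 3 (E)-but-2-enylboronic acid pinacol ester
Product: 5 (1S,2S)-1-[3-(benzyloxy)-4,5-dimethoxyphenyl]-2-methylbut-3-en-1-ol, via borate ester 4 (not isolated)
Conditions: (S)-3,3'-bis(2,4,6-triisopropylphenyl)-1,1'-binaphthyl-2,2'-diyl hydrogen phosphate (5 mol%), 4 Å MS, toluene, −30 °C; then aq. NaHCO3, rt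
Reagents that add atoms: none
Why: Chiral-phosphoric-acid-catalysed crotylboration runs through a closed chair (Zimmerman–Traxler) transition state, so the E-boronate should give the anti relationship, and the acid hydrogen-bonded to a boronate oxygen should select the Si face of the aldehyde, setting both centres as (1S,2S).

Step 3
Reactants: 5 (1S,2S)-1-[3-(benzyloxy)-4,5-dimethoxyphenyl]-2-methylbut-3-en-1-ol
Product: 7 (1S,2S)-1-[3-(benzyloxy)-4,5-dimethoxyphenyl]-2-methylbutane-1,4-diol, via alkylborane 6 (not isolated)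
Conditions: 9-BBN (2.5 equiv), THF, 0 °C → rt; then aq. NaOH, H2O2, 0 °C → rt
Reagents that add atoms: hydrogen peroxide, OO
Why: Anti-Markovnikov hydroboration of the monosubstituted alkene with 9-BBN and oxidation of the C–B bond give the primary alcohol without touching either stereocentre.

Step 4
Reactants: 7 (1S,2S)-1-[3-(benzyloxy)-4,5-dimethoxyphenyl]-2-methylbutane-1,4-diol
Product: 9 (4S,5S)-5-[3-(benzyloxy)-4,5-dimethoxyphenyl]-4-methyldihydrofuran-2(3H)-one, via lactol 8 (not isolated)
Conditions: TEMPO (0.2 equiv), PhI(OAc)2 (2.5 equiv), CH2Cl2, rt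
Reagents that add atoms: none
Why: In this oxoammonium-mediated oxidative lactonisation the primary alcohol is oxidised first, the hydroxy aldehyde closes to lactol 8 and this is oxidised to the lactone; the anti diol therefore becomes the trans-lactone with C4 and C5 unchanged.

Step 5
Reactants: 9 (4S,5S)-5-[3-(benzyloxy)-4,5-dimethoxyphenyl]-4-methyldihydrofuran-2(3H)-one
Product: 11 {[(4S,5S)-5-[3-(benzyloxy)-4,5-dimethoxyphenyl]-4-methyl-4,5-dihydrofuran-2-yl]oxy}(tert-butyl)dimethylsilane, via lithium enolate 10 (not isolated)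
Conditions: LiN(iPr)2 (1.15 equiv), THF, −78 °C; TBSCl (1.3 equiv), DMPU, −78 °C → rt; pentane, filtration, no aqueous work-up, used crude
Reagents that add atoms: tert-butyldimethylsilyl chloride, CC(C)(C)[Si](C)(C)Cl
Why: Kinetic enolisation of the lactone and O-silylation in the presence of DMPU give the silyl ketene acetal; the C4 and C5 hydrogens are not acidic enough to be removed at −78 °C.

Step 6
Reactants: 12 methyl 2-oxo-2H-pyran-5-carboxylate (methyl coumalate)
Product: 14 methyl 3-bromo-2-oxo-2H-pyran-5-carboxylate, via dibromide 13 (not isolated)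
Conditions: Br2 (1.05 equiv), CH2Cl2, rt; then Et3N (1.2 equiv), 0 °C
Reagents that add atoms: bromine, BrBr
Why: Bromine adds across C3=C4, the more electron-rich double bond of the pyrone, and triethylamine removes the acidic C3–H next to the lactone carbonyl with loss of the C4 bromide (addition–elimination), restoring the pyrone with bromine at C3.

Step 7
Reactants: 11 {[(4S,5S)-5-[3-(benzyloxy)-4,5-dimethoxyphenyl]-4-methyl-4,5-dihydrofuran-2-yl]oxy}(tert-butyl)dimethylsilane; 14 methyl 3-bromo-2-oxo-2H-pyran-5-carboxylate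
Product: 17 methyl (2S,3S)-2-[3-(benzyloxy)-4,5-dimethoxyphenyl]-7-bromo-3-methyl-2,3-dihydrobenzofuran-5-carboxylate, via bridged lactone 15 (not isolated), via diene 16 (not isolated)
Conditions: 14 (1.5 equiv), 4 Å MS, toluene, 80 → 120 °C, sealed tube
Reagents that add atoms: none
Why: The nucleophilic ketene-acetal carbon (future C3a) bonds to C6 of the electron-poor pyrone and the acetal carbon (future C7a) to C3 in a [4+2] cycloaddition with inverse electron demand, concerted but asynchronous or by way of a zwitterion, giving bridged lactone 15; this loses CO2 by cycloreversion to diene 16, which aromatises by 1,2-elimination of tert-butyldimethylsilanol. The closest known reaction is the benzannulation of coumalate esters and 3-bromo-2-pyrones with ketene acetals and silyl enol ethers to para-oxygenated benzoates; the endocyclic lactone-derived silyl donor and the 3-bromo substituent on a coumalate go beyond the reported examples. Ring A is closed by cycloaddition (two σ-bonds, C7a–C7 and C3a–C4) onto the preformed ring B and made aromatic by cycloreversion and elimination. No new stereocentre survives, and C2 and C3 are untouched because neither carries an acidic hydrogen or a leaving group involved in the sequence. The regiochemistry (ester at C5, bromine at C7) should follow from polarity, the donor carbon attacking the pyrone carbon that is β to the ester and vinylogous to the lactone carbonyl. The aromatisation must expel silanol and not the ring oxygen, which is expected because silanolate is the better leaving group and the ring oxygen is the better donor to the developing oxocarbenium ion.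

Step 8
Reactants: 17 methyl (2S,3S)-2-[3-(benzyloxy)-4,5-dimethoxyphenyl]-7-bromo-3-methyl-2,3-dihydrobenzofuran-5-carboxylate
Product: 18 methyl (2S,3S)-2-[3-(benzyloxy)-4,5-dimethoxyphenyl]-7-methoxy-3-methyl-2,3-dihydrobenzofuran-5-carboxylate
Conditions: CuI (0.3 equiv), NaOMe (6 equiv), dry MeOH/DMF, 100 °C
Reagents that add atoms: sodium methoxide, [Na+].[O-]C
Why: Ullmann-type copper-catalysed methoxylation of an aryl bromide ortho to an ether oxygen is established for bromoguaiacol-type arenes; exchange at the methyl ester is degenerate and the benzylic C–H bonds at C2 and C3 are not acidic enough to epimerise.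

Step 9
Reactants: 18 methyl (2S,3S)-2-[3-(benzyloxy)-4,5-dimethoxyphenyl]-7-methoxy-3-methyl-2,3-dihydrobenzofuran-5-carboxylate
Product: 19 methyl (2S,3S)-2-(3-hydroxy-4,5-dimethoxyphenyl)-7-methoxy-3-methyl-2,3-dihydrobenzofuran-5-carboxylate
Conditions: H2 (1 atm), Pd/C (10% Pd on carbon), EtOAc, rt, stopped after one equivalent of H2
Reagents that add atoms: none
Why: Hydrogenolysis of the benzyl aryl ether is done before any alkene is present; the secondary, ring-bound C2–O1 benzylic bond should be cleaved much more slowly under neutral conditions.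

Step 10
Reactants: 19 methyl (2S,3S)-2-(3-hydroxy-4,5-dimethoxyphenyl)-7-methoxy-3-methyl-2,3-dihydrobenzofuran-5-carboxylate
Product: 20 5-[(2S,3S)-5-(hydroxymethyl)-7-methoxy-3-methyl-2,3-dihydrobenzofuran-2-yl]-2,3-dimethoxyphenol
Conditions: iBu2AlH (4 equiv), CH2Cl2/THF, −78 → 0 °C; aq. potassium sodium tartrate
Reagents that add atoms: none
Why: Hydride reduction of the aryl ester to the primary alcohol is reliable, whereas stopping at the aldehyde is not; one equivalent of hydride is consumed by the phenol, which is carried as its aluminium phenoxide.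

Step 11
Reactants: 20 5-[(2S,3S)-5-(hydroxymethyl)-7-methoxy-3-methyl-2,3-dihydrobenzofuran-2-yl]-2,3-dimethoxyphenol
Product: 21 (2S,3S)-2-(3-hydroxy-4,5-dimethoxyphenyl)-7-methoxy-3-methyl-2,3-dihydrobenzofuran-5-carbaldehyde
Conditions: MnO2 (activated, 15 equiv), CH2Cl2, rt
Reagents that add atoms: none
Why: Manganese dioxide oxidises the electron-rich benzylic alcohol selectively and should tolerate the guaiacol-type phenol over a short reaction time.

Step 12
Reactants: 21 (2S,3S)-2-(3-hydroxy-4,5-dimethoxyphenyl)-7-methoxy-3-methyl-2,3-dihydrobenzofuran-5-carbaldehyde; 22 5-(ethylsulfonyl)-1-phenyl-1H-tetrazole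
Product: 23 5-[(2S,3S)-7-methoxy-3-methyl-5-[(E)-prop-1-enyl]-2,3-dihydrobenzofuran-2-yl]-2,3-dimethoxyphenol
Conditions: 22 (2.2 equiv), KN(SiMe3)2 (3.2 equiv, one equivalent used first to form the phenoxide of 21), DME, −60 °C → rt; aq. NH4Cl
Reagents that add atoms: none
Why: Julia–Kocienski olefination (addition of the metalated sulfone, Smiles rearrangement, loss of SO2 and tetrazolate) with a potassium counter-ion in DME should favour the E-alkene from an aromatic aldehyde; the phenoxide is inert and is reprotonated on work-up to give the target.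

**Compound list**

1 | 3-hydroxy-4,5-dimethoxybenzaldehyde | O=Cc1cc(O)c(OC)c(OC)c1 | starting material
2 | 3-(benzyloxy)-4,5-dimethoxybenzaldehyde | O=Cc1cc(OCc2ccccc2)c(OC)c(OC)c1 | intermediate
3 | (E)-but-2-enylboronic acid pinacol ester | C/C=C/CB1OC(C)(C)C(C)(C)O1 | starting material
4 | 2-{[(1S,2S)-1-[3-(benzyloxy)-4,5-dimethoxyphenyl]-2-methylbut-3-en-1-yl]oxy}-4,4,5,5-tetramethyl-1,3,2-dioxaborolane (borate ester, not isolated) | C=C[C@H](C)[C@@H](c1cc(OCc2ccccc2)c(OC)c(OC)c1)OB1OC(C)(C)C(C)(C)O1 | intermediate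
5 | (1S,2S)-1-[3-(benzyloxy)-4,5-dimethoxyphenyl]-2-methylbut-3-en-1-ol | C=C[C@H](C)[C@@H](c1cc(OCc2ccccc2)c(OC)c(OC)c1)O | intermediate
6 | (1S,2S)-4-(9-borabicyclo[3.3.1]nonan-9-yl)-1-[3-(benzyloxy)-4,5-dimethoxyphenyl]-2-methylbutan-1-ol (alkylborane, not isolated, drawn with the hydroxyl free) | C1CCC2CCCC1B2CC[C@H](C)[C@@H](c1cc(OCc2ccccc2)c(OC)c(OC)c1)O | intermediate
7 | (1S,2S)-1-[3-(benzyloxy)-4,5-dimethoxyphenyl]-2-methylbutane-1,4-diol | OCC[C@H](C)[C@@H](c1cc(OCc2ccccc2)c(OC)c(OC)c1)O | intermediate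
8 | (4S,5S)-5-[3-(benzyloxy)-4,5-dimethoxyphenyl]-4-methyltetrahydrofuran-2-ol (lactol, anomers, not isolated) | OC1C[C@H](C)[C@@H](c2cc(OCc3ccccc3)c(OC)c(OC)c2)O1 | intermediate
9 | (4S,5S)-5-[3-(benzyloxy)-4,5-dimethoxyphenyl]-4-methyldihydrofuran-2(3H)-one | O=C1C[C@H](C)[C@@H](c2cc(OCc3ccccc3)c(OC)c(OC)c2)O1 | intermediate
10 | lithium (4S,5S)-5-[3-(benzyloxy)-4,5-dimethoxyphenyl]-4-methyl-4,5-dihydrofuran-2-olate (not isolated) | [Li]OC1=C[C@H](C)[C@@H](c2cc(OCc3ccccc3)c(OC)c(OC)c2)O1 | intermediate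
11 | {[(4S,5S)-5-[3-(benzyloxy)-4,5-dimethoxyphenyl]-4-methyl-4,5-dihydrofuran-2-yl]oxy}(tert-butyl)dimethylsilane | CC(C)(C)[Si](C)(C)OC1=C[C@H](C)[C@@H](c2cc(OCc3ccccc3)c(OC)c(OC)c2)O1 | intermediate
12 | methyl 2-oxo-2H-pyran-5-carboxylate (methyl coumalate) | COC(=O)C1=COC(=O)C=C1 | starting material
13 | methyl 3,4-dibromo-2-oxo-3,4-dihydro-2H-pyran-5-carboxylate (racemic, not isolated) | COC(=O)C1=COC(=O)C(Br)C1Br | intermediate
14 | methyl 3-bromo-2-oxo-2H-pyran-5-carboxylate | COC(=O)C1=COC(=O)C(Br)=C1 | intermediate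
15 | methyl (2S,3S)-2-[3-(benzyloxy)-4,5-dimethoxyphenyl]-7-bromo-7a-[(tert-butyldimethylsilyl)oxy]-3-methyl-9-oxo-2,3,3a,4,7,7a-hexahydro-4,7-(epoxymethano)benzofuran-5-carboxylate (bridged lactone, new centres undefined, not isolated) | CC(C)(C)[Si](C)(C)OC13C2(Br)C(=O)OC(C(C(=O)OC)=C2)C3[C@H](C)[C@@H](c2cc(OCc4ccccc4)c(OC)c(OC)c2)O1 | intermediate
16 | methyl (2S,3S)-2-[3-(benzyloxy)-4,5-dimethoxyphenyl]-7-bromo-7a-[(tert-butyldimethylsilyl)oxy]-3-methyl-2,3,3a,7a-tetrahydrobenzofuran-5-carboxylate (diene, new centres undefined, not isolated) | CC(C)(C)[Si](C)(C)OC12C(Br)=CC(C(=O)OC)=CC1[C@H](C)[C@@H](c1cc(OCc3ccccc3)c(OC)c(OC)c1)O2 | intermediate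
17 | methyl (2S,3S)-2-[3-(benzyloxy)-4,5-dimethoxyphenyl]-7-bromo-3-methyl-2,3-dihydrobenzofuran-5-carboxylate | COC(=O)c1cc(Br)c2c(c1)[C@H](C)[C@@H](c1cc(OCc3ccccc3)c(OC)c(OC)c1)O2 | intermediate
18 | methyl (2S,3S)-2-[3-(benzyloxy)-4,5-dimethoxyphenyl]-7-methoxy-3-methyl-2,3-dihydrobenzofuran-5-carboxylate | COC(=O)c1cc(OC)c2c(c1)[C@H](C)[C@@H](c1cc(OCc3ccccc3)c(OC)c(OC)c1)O2 | intermediate
19 | methyl (2S,3S)-2-(3-hydroxy-4,5-dimethoxyphenyl)-7-methoxy-3-methyl-2,3-dihydrobenzofuran-5-carboxylate | COC(=O)c1cc(OC)c2c(c1)[C@H](C)[C@@H](c1cc(O)c(OC)c(OC)c1)O2 | intermediate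
20 | 5-[(2S,3S)-5-(hydroxymethyl)-7-methoxy-3-methyl-2,3-dihydrobenzofuran-2-yl]-2,3-dimethoxyphenol | OCc1cc(OC)c2c(c1)[C@H](C)[C@@H](c1cc(O)c(OC)c(OC)c1)O2 | intermediate
21 | (2S,3S)-2-(3-hydroxy-4,5-dimethoxyphenyl)-7-methoxy-3-methyl-2,3-dihydrobenzofuran-5-carbaldehyde | O=Cc1cc(OC)c2c(c1)[C@H](C)[C@@H](c1cc(O)c(OC)c(OC)c1)O2 | intermediate
22 | 5-(ethylsulfonyl)-1-phenyl-1H-tetrazole | CCS(=O)(=O)c1nnnn1-c1ccccc1 | starting material
23 | 5-[(2S,3S)-7-methoxy-3-methyl-5-[(E)-prop-1-enyl]-2,3-dihydrobenzofuran-2-yl]-2,3-dimethoxyphenol (CNP0299956.1) | C/C=C/c1cc(OC)c2c(c1)[C@H](C)[C@@H](c1cc(O)c(OC)c(OC)c1)O2 | target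

**Step count**

Total: 12 steps. Longest linear sequence: 11 steps (steps 1–5 and 7–12, from 1 to 23); step 6 is the one-step side branch.

**Steps most likely to fail**

1. Step 7. After cycloaddition and loss of CO2, diene 16 may aromatise by expelling the ring oxygen, which opens ring B, instead of expelling silanol. Crowding at the new C7a–C7 bond may also slow ring closure, so that silyl transfer and hydrolysis of 11 compete.
 Fallback, from 9 back to 17: the order of ring formation is reversed, so that ring A is built on an open-chain donor in which both acetal oxygens are silylated, and ring B is closed afterwards.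
 - Saponification of lactone 9 (KOH, MeOH/H2O, evaporation) should give potassium (3S,4S)-4-[3-(benzyloxy)-4,5-dimethoxyphenyl]-4-hydroxy-3-methylbutanoate F1.
 - TBSCl and imidazole in DMF should convert it into the silyl ether silyl ester F2.
 - LiN(iPr)2 then TBSCl (THF, DMPU, −78 °C) should give the bis-silyl ketene acetal F3.
 - Heating F3 with 14 in toluene should give, after loss of CO2 and of either silanol, the aryl silyl ether methyl 3-bromo-4-[(tert-butyldimethylsilyl)oxy]-5-{(1S,2S)-1-[3-(benzyloxy)-4,5-dimethoxyphenyl]-1-[(tert-butyldimethylsilyl)oxy]propan-2-yl}benzoate F4.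
 - Bu4NF/AcOH in THF should free the phenol alcohol F5.
 - Catalytic TsOH·H2O in CH2Cl2 should close ring B through the benzylic cation stabilised by the para-methoxy group, with the aryl group settling trans to the C3 methyl, to give 17.

2. Step 8. Protodebromination and saponification of the ester by adventitious hydroxide may outrun the slow C–O coupling at the position flanked by the ring oxygen.
 Fallback, from 17 back to 18: the oxygen is introduced through boron instead of by copper-mediated substitution.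
 - Borylation (B2pin2, PdCl2(dppf), KOAc, dioxane, 90 °C) should give the aryl boronate F6.
 - Oxidation (NaBO3·4H2O, THF/H2O, rt) should give the 7-hydroxy compound F7.
 - Methylation (MeI, K2CO3, DMF) should give 18; the other phenol is still benzylated at this stage.

3. Step 12. The aldehyde reacts as a sparingly soluble potassium phenoxide, which may leave conversion incomplete and erode the kinetic E selectivity of the sulfone addition.
 Fallback, from 21 back to 23: the geometry is set by equilibration instead of kinetic control.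
 - Wittig ethylidenation (Ph3PEtBr, KOtBu, 3 equiv each, THF, 0 °C → rt) should give the propenyl compound as an E/Z mixture that contains the (Z)-isomer F8.
 - The mixture is then isomerised to the thermodynamically favoured E-alkene 23 with PdCl2(MeCN)2 (5 mol%) in CH2Cl2 at rt.

**Further compounds**

F1 | step 7 | potassium (3S,4S)-4-[3-(benzyloxy)-4,5-dimethoxyphenyl]-4-hydroxy-3-methylbutanoate | [K+].[O-]C(=O)C[C@H](C)[C@@H](c1cc(OCc2ccccc2)c(OC)c(OC)c1)O
F2 | step 7 | tert-butyldimethylsilyl (3S,4S)-4-[3-(benzyloxy)-4,5-dimethoxyphenyl]-4-[(tert-butyldimethylsilyl)oxy]-3-methylbutanoate | CC(C)(C)[Si](C)(C)OC(=O)C[C@H](C)[C@@H](c1cc(OCc2ccccc2)c(OC)c(OC)c1)O[Si](C)(C)C(C)(C)C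
F3 | step 7 | {[(3S,4S)-4-[3-(benzyloxy)-4,5-dimethoxyphenyl]-4-[(tert-butyldimethylsilyl)oxy]-3-methylbut-1-ene-1,1-diyl]bis(oxy)}bis(tert-butyldimethylsilane) | CC(C)(C)[Si](C)(C)OC(O[Si](C)(C)C(C)(C)C)=C[C@H](C)[C@@H](c1cc(OCc2ccccc2)c(OC)c(OC)c1)O[Si](C)(C)C(C)(C)C
F4 | step 7 | methyl 3-bromo-4-[(tert-butyldimethylsilyl)oxy]-5-{(1S,2S)-1-[3-(benzyloxy)-4,5-dimethoxyphenyl]-1-[(tert-butyldimethylsilyl)oxy]propan-2-yl}benzoate | COC(=O)c1cc(Br)c(O[Si](C)(C)C(C)(C)C)c(c1)[C@H](C)[C@@H](c1cc(OCc2ccccc2)c(OC)c(OC)c1)O[Si](C)(C)C(C)(C)C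
F5 | step 7 | methyl 3-bromo-4-hydroxy-5-{(1S,2S)-1-[3-(benzyloxy)-4,5-dimethoxyphenyl]-1-hydroxypropan-2-yl}benzoate | COC(=O)c1cc(Br)c(O)c(c1)[C@H](C)[C@@H](c1cc(OCc2ccccc2)c(OC)c(OC)c1)O
F6 | step 8 | methyl (2S,3S)-2-[3-(benzyloxy)-4,5-dimethoxyphenyl]-3-methyl-7-(4,4,5,5-tetramethyl-1,3,2-dioxaborolan-2-yl)-2,3-dihydrobenzofuran-5-carboxylate | COC(=O)c1cc(B4OC(C)(C)C(C)(C)O4)c2c(c1)[C@H](C)[C@@H](c1cc(OCc3ccccc3)c(OC)c(OC)c1)O2
F7 | step 8 | methyl (2S,3S)-2-[3-(benzyloxy)-4,5-dimethoxyphenyl]-7-hydroxy-3-methyl-2,3-dihydrobenzofuran-5-carboxylate | COC(=O)c1cc(O)c2c(c1)[C@H](C)[C@@H](c1cc(OCc3ccccc3)c(OC)c(OC)c1)O2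
F8 | step 12 | 5-[(2S,3S)-7-methoxy-3-methyl-5-[(Z)-prop-1-enyl]-2,3-dihydrobenzofuran-2-yl]-2,3-dimethoxyphenol | C/C=C\c1cc(OC)c2c(c1)[C@H](C)[C@@H](c1cc(O)c(OC)c(OC)c1)O2
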